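The target in Thursday's run reads 0.02968 M at 9.6 min, from 0.0800 M of starting material, and you want to know where Saturday's flask, with the same charge, stands at 19 min.

| flask | starting material | coupling partner | free catalyst | time |
|---|---|---|---|---|
| Thursday's | 0.0800 M | 0.200 M | 0.00400 M |  |
| Wednesday's | 0.0480 M | 0.168 M | 0.00400 M |  |
| Monday's | 0.0800 M | 0.200 M | 0.0120 M |  |
| Friday's | 0.0800 M | 0.400 M | 0.00400 M |  |
| Saturday's | 0.0800 M | 0.200 M | 0.00400 M | 19 min |

| Thursday's run: time / min | Thursday's run: [target] / M | Wednesday's run: time / min | Wednesday's run: [target] / M | Monday's run: time / min | Monday's run: [target] / M | Friday's run: time / min | Friday's run: [target] / M |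
|---|---|---|---|---|---|---|---|
| 1.2 | 0.01050 | 1.2 | 0.00806 | 1.2 | 0.02899 | 1.2 | 0.01963 |
| 2.4 | 0.01706 | 2.4 | 0.01323 | 2.4 | 0.04447 | 2.4 | 0.03179 |
| 3.6 | 0.02166 | 3.6 | 0.01683 | 3.6 | 0.05462 | 3.6 | 0.04020 |
| 4.8 | 0.02494 | 4.8 | 0.01962 | 4.8 | 0.06076 | 4.8 | 0.04615 |
| 6.0 | 0.02648 | 6.0 | 0.02133 | 6.0 | 0.06518 | 6.0 | 0.05020 |
| 7.2 | 0.02822 | 7.2 | 0.02279 | 7.2 | 0.06791 | 7.2 | 0.05356 |
| 8.4 | 0.02895 | 8.4 | 0.02391 | 8.4 | 0.06971 | 8.4 | 0.05560 |
| 9.6 | 0.02968 | 9.6 | 0.02481 | 9.6 | 0.07164 | 9.6 | 0.05716 |

(each reading ± 2 × 10⁻⁴ M)

1. order of the initial rate in [coupling partner], near the charge of the Thursday's run, the rate being that where two percent of its starting material are target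
2. order of the initial rate in [starting material], near the charge of the Thursday's run, the rate being that where two percent of its starting material are target (one fixed amount of target, the same in the runs compared)
3. target in the Saturday's run at 19 min, as a share of the starting material charged

- Overall: starting material + coupling partner -> target, with free catalyst as catalyst.
- Constant volume, constant temperature.
- Readings of a species count what is bound in complexes too.
- "The second partner" is coupling partner.
- An order is taken over about fifteen percent of the charge, up and down.

Friday's run is the neighbour: it has the same starting material and free catalyst, but twice the coupling partner. Cut each run at 4.8 min, and let g be the target made in the next equal span divided by the target A made in the first. Thursday gives g = 0.190 and Friday 0.239, so the two slow on much the same clock.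

If each span yields g times the one before, the yields sum to a ceiling P∞ = A/(1−g). That is 0.0308 M for Thursday and 0.0606 M for Friday, twice as much. Thursday's ceiling is not a lack of starting material, then, since Friday's flask, with the same charge, climbs higher. With similar working lives, Friday's catalyst reads as turning faster, its first reading being 1.87 times Thursday's.

So from Thursday to Friday the turnover number P∞/C, with C the free catalyst charged, grows with R, the partner charged. Thursday's readings give 0.0260 M for the break-even partner concentration R*: the partner charged per turnover in a catalyst's working life, R* = RC/P∞. Friday's readings give 0.0264 M.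

Saturday's 19 min is about 4 spans, which leaves a fraction g⁴ of the ceiling unmade, so I expect 38.4%. First readings, taken as rough initial rates although they lie past the conversion asked about, give me an order of 0.903 in partner (Friday against Thursday). After dividing out the partner, Wednesday against Thursday gives 0.210 in starting material.

The forecast, which reads “first-order catalyst death in time, not product inhibition”, stands a little above these at 0.95, 0.22 and 39.3%.

The flask gives 0.99, 0.20 and 39.0%.

    free catalyst + starting material ⇌ catalyst-substrate complex, settled at all times (41.80 M⁻¹)
    catalyst-substrate complex + coupling partner → target + free catalyst + by-product (23.40 M⁻¹ min⁻¹)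
    catalyst-substrate complex → spent catalyst + starting material (0.4872 min⁻¹)
    starting material + coupling partner ⇌ idle substrate-reagent adduct, settled at all times (3.040 M⁻¹)

Saturday's flask stops through the passing of catalyst-substrate complex into spent catalyst: without that step it reaches 98.8% instead of 39.0%. Target and spent catalyst both leave that complex, so partner concentration weighs one exit against the other. Saturday's share reads back as an R* of 0.0256 M, beside Thursday's 0.0260 M. On Friday's charge, 0.0260 M gives an estimated ceiling of 77.0% of the starting material, and Friday's run passes half at 3.57 min.

The earlier runs and the new flask come from a simulation for an exercise, noise included.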